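**Retrosynthetic overview**
1. Kazinol I (11) ⇐ global desilylation of 10; 10 ⇐ (2R)-dibromoflavan 9 by a late double prenyl cross-coupling, so no alkene is present in the acid-mediated key step.
2. The pyran ring (O1–C2 bond) and the C2 (R) stereocentre ⇐ proposed catalytic asymmetric reductive cycloetherification of 2′-hydroxydihydrochalcone 8.
3. 8 ⇐ Heck/redox-isomerisation union (C4–C4a bond) of B-ring aryl vinyl carbinol 5 with A-ring iodophenol 7.
4. 5 ⇐ 5-bromovanillin (1) by bromination, demethylation, silylation and vinyl addition; 7 ⇐ 4-iodoresorcinol (6).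
5. Ring order: both benzene rings are purchased; only the pyran C ring is built (Step 7).

Assumptions: the chiral acid catalyst is prepared separately and not counted; mono-silylation of 4-iodoresorcinol occurs at the unhindered OH para to iodine.

**Route**

Step 1
Reactants: 1, 5-bromovanillin (3-bromo-4-hydroxy-5-methoxybenzaldehyde)
Product: 2, 2,3-dibromo-4-hydroxy-5-methoxybenzaldehyde
Conditions: Br2, Fe powder (cat.), NaOAc, AcOH, rt
Reagents that add atoms: bromine, BrBr
Why: Electrophilic aromatic bromination occurs at the remaining position para to OMe, giving 5,6-dibromovanillin.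

Step 2
Reactants: 2, 2,3-dibromo-4-hydroxy-5-methoxybenzaldehyde
Product: 3, 2,3-dibromo-4,5-dihydroxybenzaldehyde
Conditions: AlCl3, pyridine, CH2Cl2, reflux; aq HCl work-up
Reagents that add atoms: none
Why: Chelation-assisted O-demethylation of an ortho-hydroxy anisole (AlCl3/pyridine), to which the aldehyde and aryl bromides are inert.

Step 3
Reactants: 3, 2,3-dibromo-4,5-dihydroxybenzaldehyde
Product: 4, 2,3-dibromo-4,5-bis(tert-butyldimethylsilyloxy)benzaldehyde
Conditions: TBSCl, imidazole, DMAP (cat.), DMF, rt
Reagents that add atoms: tert-butyldimethylsilyl chloride, CC(C)(C)[Si](C)(C)Cl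
Why: Standard phenol silylation; TBS is later removed by fluoride, the only deprotection mild enough for an ortho-prenyl catechol.

Step 4
Reactants: 4, 2,3-dibromo-4,5-bis(TBSO)benzaldehyde
Product: 5, (±)-1-[2,3-dibromo-4,5-bis(TBSO)phenyl]prop-2-en-1-ol
Conditions: vinylMgBr, THF, −78 to −20 °C
Reagents that add atoms: vinylmagnesium bromide, C=C[Mg]Br
Why: Grignard 1,2-addition to the aldehyde (no Br/Mg exchange with a vinyl Grignard at low temperature); the racemic carbinol centre is erased in Step 6.

Step 5
Reactants: 6, 4-iodoresorcinol (4-iodobenzene-1,3-diol)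
Product: 7, 2-iodo-5-(triisopropylsilyloxy)phenol
Conditions: TIPSCl (1.05 equiv), imidazole, CH2Cl2, 0 °C
Reagents that add atoms: triisopropylsilyl chloride, CC(C)[Si](Cl)(C(C)C)C(C)C
Why: Sterically controlled mono-silylation: the bulky TIPS group goes on the OH remote from iodine, leaving the ortho-iodophenol OH that becomes O1.

Step 6
Reactants: 5, (±)-1-[2,3-dibromo-4,5-bis(TBSO)phenyl]prop-2-en-1-ol; 7, 2-iodo-5-(TIPSO)phenol
Product: 8, 1-[2,3-dibromo-4,5-bis(TBSO)phenyl]-3-[2-hydroxy-4-(TIPSO)phenyl]propan-1-one
Conditions: Pd(OAc)2 (5 mol %), n-Bu4NCl, NaHCO3, DMF, 50 °C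
Reagents that add atoms: none (both partners are numbered reactants)
Why: Heck arylation of a secondary allylic alcohol under Jeffery conditions; β-hydride elimination towards the carbinol C–H gives the saturated β-aryl ketone directly, and ligand-free Pd at 50 °C inserts into the aryl iodide but not the hindered aryl bromides.

Step 7
Reactants: 8, 1-[2,3-dibromo-4,5-bis(TBSO)phenyl]-3-[2-hydroxy-4-(TIPSO)phenyl]propan-1-one
Product: 9, (2R)-2-[2,3-dibromo-4,5-bis(TBSO)phenyl]-7-(TIPSO)chroman
Conditions: confined chiral IDPi Brønsted acid (BINOL-derived imidodiphosphorimidate, N-triflyl core, 3 mol %), di-tert-butyl Hantzsch ester (1.3 equiv), 5 Å MS, toluene, −20 to 0 °C; Et3N quench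
Reagents that add atoms: none (hydride and proton only; water is lost)
Why: Proposed new method: ketone 8 equilibrates with its cyclic hemiketal (2-aryl-chroman-2-ol), which the strong confined acid dehydrates to a 2-aryl-3,4-dihydrochromenylium (cyclic oxocarbenium) ion held as a contact ion pair in the chiral anion; the Hantzsch ester, hydrogen-bonded through N–H to the same anion, delivers hydride to one face of C2, so the O1–C2 ring bond and the C2 stereocentre are made in one operation. The aryl ketone itself is inert to the Hantzsch ester, the pyridinium by-product returns the proton, and the electron-poor dibromoaryl group disfavours re-ionisation of the product. The closest known reaction types are chiral-phosphate/Hantzsch-ester reductions of benzopyrylium and cyclic iminium ions and IDPi-controlled nucleophile additions to cyclic oxocarbenium ions. The sense of induction cannot be predicted and must be found by experiment; the catalyst enantiomer that gives (2R) is used, assigned by chiral HPLC against material from the fallback route.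

Step 8
Reactants: 9, (2R)-2-[2,3-dibromo-4,5-bis(TBSO)phenyl]-7-(TIPSO)chroman
Product: 10, (2R)-2-[4,5-bis(TBSO)-2,3-bis(3-methylbut-2-en-1-yl)phenyl]-7-(TIPSO)chroman
Conditions: prenylBpin (4 equiv), Pd(OAc)2 / bulky di-tert-butyl biarylphosphine (α-selective system, e.g. t-BuXPhos class; ligand identity to be confirmed), aq K3PO4, THF, 40 °C
Reagents that add atoms: prenylboronic acid pinacol ester, CC(C)=CCB1OC(C)(C)C(C)(C)O1 (two equivalents incorporated)
Why: Double Suzuki–Miyaura coupling with ligand-controlled α-selectivity gives the linear prenyl groups at C2′ and C3′; the C2 benzylic ether stereocentre is not involved and is retained.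

Step 9
Reactants: 10, (2R)-2-[4,5-bis(TBSO)-2,3-diprenylphenyl]-7-(TIPSO)chroman
Product: 11, (+)-(2R)-kazinol I
Conditions: TBAF, AcOH (buffer), THF, 0 °C, argon; pH 5–6 work-up
Reagents that add atoms: none
Why: Fluoride desilylation of all three aryl silyl ethers under buffered, non-acidic, oxygen-free conditions avoids prenyl cyclisation onto the ortho phenol and catechol oxidation; C2 is untouched.

**Compound list**
1 | 5-bromovanillin | O=Cc1cc(Br)c(O)c(OC)c1 | starting material
2 | 2,3-dibromo-4-hydroxy-5-methoxybenzaldehyde | O=Cc1cc(OC)c(O)c(Br)c1Br | intermediate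
3 | 2,3-dibromo-4,5-dihydroxybenzaldehyde | O=Cc1cc(O)c(O)c(Br)c1Br | intermediate
4 | 2,3-dibromo-4,5-bis(TBSO)benzaldehyde | O=Cc1cc(O[Si](C)(C)C(C)(C)C)c(O[Si](C)(C)C(C)(C)C)c(Br)c1Br | intermediate
5 | (±)-1-[2,3-dibromo-4,5-bis(TBSO)phenyl]prop-2-en-1-ol | C=CC(O)c1cc(O[Si](C)(C)C(C)(C)C)c(O[Si](C)(C)C(C)(C)C)c(Br)c1Br | intermediate
6 | 4-iodoresorcinol | Oc1ccc(I)c(O)c1 | starting material
7 | 2-iodo-5-(triisopropylsilyloxy)phenol | Oc1cc(O[Si](C(C)C)(C(C)C)C(C)C)ccc1I | intermediate
8 | 1-[2,3-dibromo-4,5-bis(TBSO)phenyl]-3-[2-hydroxy-4-(TIPSO)phenyl]propan-1-one | O=C(CCc1ccc(O[Si](C(C)C)(C(C)C)C(C)C)cc1O)c1cc(O[Si](C)(C)C(C)(C)C)c(O[Si](C)(C)C(C)(C)C)c(Br)c1Br | intermediate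
9 | (2R)-2-[2,3-dibromo-4,5-bis(TBSO)phenyl]-7-(TIPSO)chroman | Brc1c([C@H]2CCc3ccc(O[Si](C(C)C)(C(C)C)C(C)C)cc3O2)cc(O[Si](C)(C)C(C)(C)C)c(O[Si](C)(C)C(C)(C)C)c1Br | intermediate
10 | (2R)-2-[4,5-bis(TBSO)-2,3-diprenylphenyl]-7-(TIPSO)chroman | CC(C)=CCc1c([C@H]2CCc3ccc(O[Si](C(C)C)(C(C)C)C(C)C)cc3O2)cc(O[Si](C)(C)C(C)(C)C)c(O[Si](C)(C)C(C)(C)C)c1CC=C(C)C | intermediate
11 | (+)-(2R)-kazinol I | CC(C)=CCc1c([C@H]2CCc3ccc(O)cc3O2)cc(O)c(O)c1CC=C(C)C | target

**Totals**
Total steps: 9. Longest linear sequence: 8 (Steps 1–4, 6–9).

**Three steps most likely to fail, with fallbacks**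
1. Step 7 (proposed asymmetric reductive cycloetherification): risks are low ee or a sluggish hindered hydride transfer. Fallback (known chemistry): reduce 8 with (R)-Me-CBS/BH3·SMe2 to the (S)-carbinol, then close the ring by intramolecular Mitsunobu etherification (PPh3, DIAD) with inversion to give (2R)-9.
2. Step 8 (late double prenylation of a hindered vicinal dibromide): risks are incomplete second coupling, branched isomer, or partial TBS loss under aqueous base. Fallback: install both prenyls at the start by base-free Stille coupling of aldehyde 4 with tributyl(prenyl)stannane, carry the diprenyl series through Steps 4 and 6, and close the ring by CBS/Mitsunobu, which is indifferent to prenyl groups.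
3. Step 6 (Heck/isomerisation): risks are competing insertion into the ortho C–Br bond or allylic-alcohol side products. Fallback: chalcone route — convert 4 to the methyl ketone (MeMgBr, then DMP), condense with 2-hydroxy-4-(TIPSO)benzaldehyde (LiHMDS aldol, MsCl/Et3N dehydration), and reduce the enone C=C with Stryker's reagent to reach the same ketone 8. This also removes the reliance on the regioselective silylation in Step 5.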